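**Retrosynthetic overview**

1. Numbering: carbocycle C1–C6 (C1 side chain, C2 OTig, C3/C4 oxirane with the C4 methyl, C5 ketone, C6 OAc); chain C7(=C14H2)–C8(OTig)–C9–C10/C11 oxirane. Last disconnections: C10/C11 oxirane (Shi epoxidation), both tiglates (acylation of the C2,C8-diol with two molecules of tiglic acid), C3/C4 oxirane (hydroxyl-directed nucleophilic epoxidation of the 4-methyl enone), C4 methyl (α-iodination, Stille coupling).
2. The enone comes from a β-hydroxy ketone. Its carbocycle is closed by a mercury-catalysed Ferrier carbocyclization of hex-5-enopyranoside 18, forming C3–C4 (sugar C1–C6); this is the only C–C ring closure.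
3. Feature used: ring atoms C2 (O), C1 (C-branch) and C6 (O), lying between the C5 ketone and the oxygenated C3, are C2, C3 and C4 of a 3-C-branched α-D-mannopyranoside (branch cis to O2, trans to O4). Sugar C5 becomes the ketone, sugar C1 the C3 carbinol and sugar C6 the C4 methylene.
4. The branch is grown on a D-arabino-3-ulose: one-carbon homologation to the equatorial 3-C-formyl sugar, methyl ketone, alkenyl triflate, CrCl2/NiCl2 coupling with 4-methylpent-3-enal (C7–C8), then CBS reduction (C8).
5. Ring order: the pyranose and benzylidene rings arrive with epoxide 1 and are sacrificial; then the carbocycle (step 16), the C3/C4 oxirane (step 21) and the C10/C11 oxirane (step 23).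

Key step: step 16

Remark: epoxide 1 is taken as a purchasable compound (otherwise three routine steps from methyl α-D-glucopyranoside); its C2 is inverted in step 1, so from compound 5 onward the pyranoside has the D-manno arrangement at C2–C4; sugar numbering is used for pyranosides and target numbering for carbocycles; PMB = 4-methoxybenzyl, Tig = (E)-2-methylbut-2-enoyl.

**Route**

Step 1
Reactants: 1 methyl 2,3-anhydro-4,6-O-benzylidene-α-D-allopyranoside
Product: 2 methyl 4,6-O-benzylidene-2-O-(4-methoxybenzyl)-α-D-altropyranoside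
Conditions: 4-MeOC6H4CH2OH (excess), NaH (0.3 equiv), 1,4-dioxane, 100 °C
Reagents that add atoms: 4-methoxybenzyl alcohol, COc1ccc(CO)cc1
Why: Alkoxide opening of the conformationally locked epoxide is trans-diaxial (Fürst–Plattner rule), so the nucleophile enters at C2 from the β face with inversion and leaves the axial 3-OH free, which puts the PMB ether on the axial manno-type O2 without any diol differentiation.

Step 2
Reactants: 2 the 2-O-PMB altropyranoside
Product: 3 methyl 4,6-O-benzylidene-2-O-(4-methoxybenzyl)-α-D-arabino-hexopyranosid-3-ulose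
Conditions: Dess–Martin periodinane, CH2Cl2, rt
Reagents that add atoms: none
Why: Dess–Martin oxidation converts the hindered axial secondary alcohol into the ketone without base, which protects the axial C2 ether of the α-alkoxy ketone from epimerisation.

Step 3
Reactants: 3 the 2-O-PMB D-arabino-3-ulose
Product: 4 methyl 4,6-O-benzylidene-3-deoxy-3-C-(methoxymethylene)-2-O-(4-methoxybenzyl)-α-D-arabino-hexopyranoside (E/Z mixture)
Conditions: Ph3P(CH2OMe)Cl, KN(SiMe3)2, THF, 0 °C → rt
Reagents that add atoms: (methoxymethyl)triphenylphosphonium chloride, COC[P+](c1ccccc1)(c1ccccc1)c1ccccc1.[Cl-]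
Why: Wittig olefination with the reactive methoxymethylene ylide homologates the ketone by one carbon, and the equatorial C2–H of the ulose is poorly aligned with the carbonyl π system, so enolisation by the ylide should not compete.

Step 4
Reactants: 4 the 3-C-methoxymethylene sugar
Product: 5 methyl 4,6-O-benzylidene-3-deoxy-3-C-formyl-2-O-(4-methoxybenzyl)-α-D-mannopyranoside
Conditions: 0.5 M HCl, THF/H2O, 0 °C → rt (brief); then Et3N, rt
Reagents that add atoms: water, O
Why: Enol ether hydrolysis (protonation at C3, collapse of the hemiacetal) gives the aldehyde and sets C3, because both axial protonation from the α face and enol-mediated equilibration favour the equatorial formyl group, whose axial epimer would clash 1,3-diaxially with the anomeric methoxy group; the branch thus ends cis to O2 and trans to O4.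

Step 5
Reactants: 5 the equatorial 3-C-formyl mannoside
Product: 6 methyl 4,6-O-benzylidene-3-deoxy-3-C-(1-hydroxyethyl)-2-O-(4-methoxybenzyl)-α-D-mannopyranoside (both carbinol epimers)
Conditions: MeMgBr, THF, −78 °C
Reagents that add atoms: methylmagnesium bromide, C[Mg]Br
Why: Grignard 1,2-addition to the aldehyde at low temperature outruns enolisation, and the configuration of the new carbinol is irrelevant because it is oxidised in the next step.

Step 6
Reactants: 6 the 3-C-(1-hydroxyethyl) mannoside
Product: 7 methyl 3-C-acetyl-4,6-O-benzylidene-3-deoxy-2-O-(4-methoxybenzyl)-α-D-mannopyranoside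
Conditions: Dess–Martin periodinane, CH2Cl2, rt
Reagents that add atoms: none
Why: Dess–Martin oxidation gives the methyl ketone without base, and its equatorial acetyl group is also the thermodynamically preferred arrangement at C3.

Step 7
Reactants: 7 the 3-C-acetyl mannoside
Product: 8 methyl 4,6-O-benzylidene-3-deoxy-2-O-(4-methoxybenzyl)-3-C-[1-(trifluoromethylsulfonyloxy)ethenyl]-α-D-mannopyranoside
Conditions: KN(SiMe3)2 added to 7 and PhNTf2, THF, −78 °C
Reagents that add atoms: N-phenylbis(trifluoromethanesulfonimide), O=S(=O)(N(c1ccccc1)S(=O)(=O)C(F)(F)F)C(F)(F)F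
Why: Kinetic deprotonation by the bulky amide takes place at the unhindered methyl group and not at the tertiary C3–H, and O-sulfonylation of that enolate (enol triflate formation) gives the 1,1-disubstituted alkenyl triflate with C3 untouched.

Step 8
Reactants: 9 4-methylpent-3-en-1-ol
Product: 10 4-methylpent-3-enal
Conditions: Dess–Martin periodinane, NaHCO3, CH2Cl2, 0 °C; used at once as a solution
Reagents that add atoms: none
Why: Buffered Dess–Martin oxidation gives the β,γ-unsaturated aldehyde without the acid or base that would move the double bond into conjugation.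

Step 9
Reactants: 8 the alkenyl triflate; 10 4-methylpent-3-enal
Product: 11 methyl 4,6-O-benzylidene-3-deoxy-3-C-(3-hydroxy-6-methylhepta-1,5-dien-2-yl)-2-O-(4-methoxybenzyl)-α-D-mannopyranoside (both C8 epimers)
Conditions: CrCl2, NiCl2 (2 mol%), DMF, rt
Reagents that add atoms: none
Why: Nozaki–Hiyama–Kishi coupling (zerovalent nickel inserts into the C–OTf bond, the alkenyl group passes to trivalent chromium and adds to the aldehyde) forms C7–C8 chemoselectively under neutral conditions, and the C8 epimers are carried on together because C8 is reset in steps 10 and 11.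

Step 10
Reactants: 11 the allylic alcohol mixture
Product: 12 methyl 4,6-O-benzylidene-3-deoxy-2-O-(4-methoxybenzyl)-3-C-(6-methyl-3-oxohepta-1,5-dien-2-yl)-α-D-mannopyranoside
Conditions: Dess–Martin periodinane, NaHCO3, CH2Cl2, 0 °C
Reagents that add atoms: none
Why: Buffered Dess–Martin oxidation of the allylic alcohol gives the α-methylene ketone under neutral conditions, which keeps the C9 methylene from enolising towards C10 and the C3–H from migrating.

Step 11
Reactants: 12 the α-methylene ketone
Product: 13 methyl 4,6-O-benzylidene-3-deoxy-3-C-[(3S)-3-hydroxy-6-methylhepta-1,5-dien-2-yl]-2-O-(4-methoxybenzyl)-α-D-mannopyranoside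
Conditions: (R)-2-methyl-CBS-oxazaborolidine, catecholborane, toluene, −78 °C
Reagents that add atoms: none
Why: Corey–Bakshi–Shibata reduction sets C8 under reagent control, since the α-branched alkenyl group (C7) acts as the large substituent and the C9 methylene as the small one, so the (R)-oxazaborolidine should give the 8S alcohol (the mirror image of the acetophenone case, where the (S)-catalyst gives the (R)-carbinol).

Step 12
Reactants: 13 the (8S)-allylic alcohol
Product: 14 methyl 4,6-O-benzylidene-3-deoxy-2-O-(4-methoxybenzyl)-3-C-[(3S)-3-(4-methoxybenzyloxy)-6-methylhepta-1,5-dien-2-yl]-α-D-mannopyranoside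
Conditions: NaH, 4-MeOC6H4CH2Cl, Bu4NI (cat.), DMF, 0 °C → rt
Reagents that add atoms: 4-methoxybenzyl chloride, COc1ccc(CCl)cc1
Why: Williamson etherification masks O8 as a second PMB ether, which, unlike an allylic ester, is inert to zerovalent palladium in step 19 and is released together with the C2 ether in step 20.

Step 13
Reactants: 14 the bis-PMB benzylidene acetal
Product: 15 methyl 3-deoxy-2-O-(4-methoxybenzyl)-3-C-[(3S)-3-(4-methoxybenzyloxy)-6-methylhepta-1,5-dien-2-yl]-α-D-mannopyranoside (4,6-diol)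
Conditions: CSA (0.1 equiv), MeOH, rt
Reagents that add atoms: none
Why: Acid-catalysed transacetalisation with methanol removes the benzylidene acetal, while the PMB ethers, the methyl glycoside and the isolated alkenes are stable to catalytic sulfonic acid at room temperature.

Step 14
Reactants: 15 the 4,6-diol
Product: 17 methyl 4-O-acetyl-3,6-dideoxy-6-iodo-2-O-(4-methoxybenzyl)-3-C-[(3S)-3-(4-methoxybenzyloxy)-6-methylhepta-1,5-dien-2-yl]-α-D-mannopyranoside, via 6-iodo-4-ol 16 (not isolated)
Conditions: PPh3, I2, imidazole (premixed), THF, 0 °C → rt; then Ac2O, DMAP, pyridine, rt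
Reagents that add atoms: iodine, II; acetic anhydride, CC(=O)OC(C)=O
Why: Appel-type (Garegg–Samuelsson) iodination is selective for the primary C6 hydroxyl, and acetylation of the remaining C4 hydroxyl in the same flask installs the ester that becomes the C6 acetate of the target.

Step 15
Reactants: 17 the 6-iodo 4-acetate
Product: 18 methyl 4-O-acetyl-3,6-dideoxy-2-O-(4-methoxybenzyl)-3-C-[(3S)-3-(4-methoxybenzyloxy)-6-methylhepta-1,5-dien-2-yl]-α-D-lyxo-hex-5-enopyranoside
Conditions: DBU, THF, 65 °C
Reagents that add atoms: none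
Why: E2 dehydroiodination of the primary iodide by the amidine base gives the exocyclic enol ether, H5 being the only β-hydrogen.

Step 16
Reactants: 18 the hex-5-enopyranoside
Product: 20 6-acetoxy-3-hydroxy-2-(4-methoxybenzyloxy)-1-[(3S)-3-(4-methoxybenzyloxy)-6-methylhepta-1,5-dien-2-yl]cyclohexan-5-one (target numbering; C1/C2/C6 as in the target; 3-OH trans to the side chain), via open-chain C6-mercurio keto aldehyde 19 (not isolated)
Conditions: Hg(OCOCF3)2 (10 mol%), acetone/H2O (2:1), rt
Reagents that add atoms: water, O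
Why: The divalent mercury salt adds to the electron-rich exocyclic enol ether (mercury on sugar C6, water on C5), the hemiketal opens to the C5 ketone, the C1 hemiacetal loses methanol, and the α-mercurio ketone 19 attacks the freed aldehyde as a mercury enolate, which forms the bond between sugar C6 and C1 (C4–C3 of the target) and returns the mercury salt to the cycle. The closest known reaction type is the Ferrier carbocyclization of 6-deoxyhex-5-enopyranosides with a catalytic mercury carboxylate. The six-membered carbocycle (C1–C6 of the target) closes by a 6-(enolexo)-exo-trig aldol addition. The only new stereocentre is the C3 carbinol, set by a chair-like aldol transition state that should place the hydroxyl trans to the equatorial C1 side chain; it is erased in step 17, so either epimer serves, and C1, C2 and C6 come through unchanged in the neutral to weakly acidic medium. The step needs mercuration of the enol ether in preference to the C7=C14 and C10=C11 alkenes, which the far higher nucleophilicity of the enol ether, the substoichiometric mercury loading and the hindered, allylic-ether-deactivated position of C7=C14 should secure.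

Step 17
Reactants: 20 the β-hydroxy ketone
Product: 22 6-acetoxy-2-(4-methoxybenzyloxy)-1-[(3S)-3-(4-methoxybenzyloxy)-6-methylhepta-1,5-dien-2-yl]cyclohex-3-en-5-one, via C3 mesylate 21 (not isolated)
Conditions: MsCl, Et3N, CH2Cl2, 0 °C → rt
Reagents that add atoms: none
Why: Mesylation of the β-hydroxy ketone followed by E1cB elimination in the same flask gives the conjugated enone, which removes the C3 carbinol centre and leaves the trans C1/C6 substituents untouched.

Step 18
Reactants: 22 the enone
Product: 23 6-acetoxy-4-iodo-2-(4-methoxybenzyloxy)-1-[(3S)-3-(4-methoxybenzyloxy)-6-methylhepta-1,5-dien-2-yl]cyclohex-3-en-5-one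
Conditions: I2, pyridine/CH2Cl2 (1:1), 0 °C → rt, dark
Reagents that add atoms: iodine, II
Why: α-Iodination by the pyridine–iodine addition–elimination sequence (Baylis–Hillman-type) places iodine on C4, the only enone α-carbon, while pyridine-complexed iodine should be too weak an electrophile for the isolated alkenes.

Step 19
Reactants: 23 the α-iodo enone
Product: 24 6-acetoxy-2-(4-methoxybenzyloxy)-1-[(3S)-3-(4-methoxybenzyloxy)-6-methylhepta-1,5-dien-2-yl]-4-methylcyclohex-3-en-5-one
Conditions: Me4Sn, Pd2(dba)3 (5 mol%), AsPh3, CuI (10 mol%), NMP, 60 °C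
Reagents that add atoms: tetramethylstannane, C[Sn](C)(C)C
Why: Stille coupling of the electron-poor alkenyl iodide with tetramethylstannane (oxidative addition to zerovalent palladium, CuI-assisted methyl transfer, reductive elimination) installs the C4 methyl group under neutral conditions that spare the α-acetoxy ketone and the allylic ether.

Step 20
Reactants: 24 the 4-methyl enone
Product: 25 6-acetoxy-2-hydroxy-1-[(3S)-3-hydroxy-6-methylhepta-1,5-dien-2-yl]-4-methylcyclohex-3-en-5-one
Conditions: DDQ, CH2Cl2/pH 7 phosphate buffer, 0 °C → rt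
Reagents that add atoms: none
Why: Oxidative PMB cleavage by DDQ (hydride abstraction from the electron-rich benzylic position, hydrolysis of the oxocarbenium ion) frees O2 and O8 together in a buffered medium that leaves the enone, the acetate and the alkenes unchanged.

Step 21
Reactants: 25 the γ-hydroxy enone diol
Product: 26 6-acetoxy-3,4-epoxy-2-hydroxy-1-[(3S)-3-hydroxy-6-methylhepta-1,5-dien-2-yl]-4-methylcyclohexan-5-one (oxirane cis to O2 and to the side chain)
Conditions: t-BuOOH (excess) premixed with LiN(SiMe3)2, THF, −40 → −20 °C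
Reagents that add atoms: tert-butyl hydroperoxide, CC(C)(C)OO
Why: In this hydroxyl-directed nucleophilic (Weitz–Scheffer) epoxidation the lithium tert-butyl peroxide held by the pseudoaxial C2 oxygen adds to C3 on the face of that oxygen and the enolate closes on the O–O bond, which sets C3 and C4 with the oxirane syn to O2 and the side chain, and only the enone responds to the nucleophilic oxidant.

Step 22
Reactants: 26 the epoxy ketone diol; 27 tiglic acid (two molecules are consumed per molecule of 26; 2.5 equiv charged)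
Product: 28 6-acetoxy-3,4-epoxy-4-methyl-2-tigloyloxy-1-[(3S)-6-methyl-3-tigloyloxyhepta-1,5-dien-2-yl]cyclohexan-5-one
Conditions: 27 (2.5 equiv), 2,4,6-Cl3C6H2COCl (2.5 equiv), Et3N, toluene, rt; then 26, DMAP, rt → 40 °C
Reagents that add atoms: tiglic acid (the second molecule of 27, which supplies the second tigloyl group), C/C=C(\C)C(=O)O
Why: Yamaguchi esterification through the mixed anhydride acylates both hindered secondary hydroxyls (O2 and O8), one molecule of tiglic acid per hydroxyl, without touching a stereocentre, and the E-configured tiglate is the stable double-bond isomer, so no isomerisation is expected.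

Step 23
Reactants: 28 the bis-tiglate
Product: 29 CNP0407453.3 (target)
Conditions: D-fructose-derived Shi ketone (1,2:4,5-di-O-isopropylidene-β-D-erythro-2,3-hexodiulo-2,6-pyranose), Oxone (2KHSO5·KHSO4·K2SO4), NaHCO3 (pH about 8), MeCN/H2O, 0 °C
Reagents that add atoms: potassium peroxymonosulfate (active component of Oxone), [K+].[O-]S(=O)(=O)OO
Why: In the Shi epoxidation the chiral dioxirane formed in the flask transfers oxygen through a spiro transition state to the electron-rich trisubstituted C10=C11 bond and should give the 10R oxirane under reagent control, while the 1,1-disubstituted C7=C14 bond and the electron-poor tiglates react far more slowly.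

**Compound list**

1 | methyl 2,3-anhydro-4,6-O-[(R)-benzylidene]-α-D-allopyranoside | CO[C@H]1O[C@@H]2CO[C@@H](c3ccccc3)O[C@H]2[C@H]3O[C@@H]13 | starting material
2 | methyl 4,6-O-benzylidene-2-O-(4-methoxybenzyl)-α-D-altropyranoside | CO[C@H]1O[C@@H]2CO[C@@H](c3ccccc3)O[C@H]2[C@@H](O)[C@@H]1OCc1ccc(OC)cc1 | intermediate
3 | methyl 4,6-O-benzylidene-2-O-(4-methoxybenzyl)-α-D-arabino-hexopyranosid-3-ulose | CO[C@H]1O[C@@H]2CO[C@@H](c3ccccc3)O[C@H]2C(=O)[C@@H]1OCc1ccc(OC)cc1 | intermediate
4 | methyl 4,6-O-benzylidene-3-deoxy-3-C-(methoxymethylene)-2-O-(4-methoxybenzyl)-α-D-arabino-hexopyranoside (E/Z mixture) | CO[C@H]1O[C@@H]2CO[C@@H](c3ccccc3)O[C@H]2C(=COC)[C@@H]1OCc1ccc(OC)cc1 | intermediate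
5 | methyl 4,6-O-benzylidene-3-deoxy-3-C-formyl-2-O-(4-methoxybenzyl)-α-D-mannopyranoside | CO[C@H]1O[C@@H]2CO[C@@H](c3ccccc3)O[C@H]2[C@H](C=O)[C@@H]1OCc1ccc(OC)cc1 | intermediate
6 | methyl 4,6-O-benzylidene-3-deoxy-3-C-(1-hydroxyethyl)-2-O-(4-methoxybenzyl)-α-D-mannopyranoside (carbinol epimers) | CO[C@H]1O[C@@H]2CO[C@@H](c3ccccc3)O[C@H]2[C@H](C(C)O)[C@@H]1OCc1ccc(OC)cc1 | intermediate
7 | methyl 3-C-acetyl-4,6-O-benzylidene-3-deoxy-2-O-(4-methoxybenzyl)-α-D-mannopyranoside | CO[C@H]1O[C@@H]2CO[C@@H](c3ccccc3)O[C@H]2[C@H](C(C)=O)[C@@H]1OCc1ccc(OC)cc1 | intermediate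
8 | methyl 4,6-O-benzylidene-3-deoxy-2-O-(4-methoxybenzyl)-3-C-[1-(trifluoromethylsulfonyloxy)ethenyl]-α-D-mannopyranoside | CO[C@H]1O[C@@H]2CO[C@@H](c3ccccc3)O[C@H]2[C@H](C(=C)OS(=O)(=O)C(F)(F)F)[C@@H]1OCc1ccc(OC)cc1 | intermediate
9 | 4-methylpent-3-en-1-ol | CC(C)=CCCO | starting material
10 | 4-methylpent-3-enal | CC(C)=CCC=O | intermediate
11 | methyl 4,6-O-benzylidene-3-deoxy-3-C-(3-hydroxy-6-methylhepta-1,5-dien-2-yl)-2-O-(4-methoxybenzyl)-α-D-mannopyranoside (C8 epimers) | CO[C@H]1O[C@@H]2CO[C@@H](c3ccccc3)O[C@H]2[C@H](C(=C)C(O)CC=C(C)C)[C@@H]1OCc1ccc(OC)cc1 | intermediate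
12 | methyl 4,6-O-benzylidene-3-deoxy-2-O-(4-methoxybenzyl)-3-C-(6-methyl-3-oxohepta-1,5-dien-2-yl)-α-D-mannopyranoside | CO[C@H]1O[C@@H]2CO[C@@H](c3ccccc3)O[C@H]2[C@H](C(=C)C(=O)CC=C(C)C)[C@@H]1OCc1ccc(OC)cc1 | intermediate
13 | methyl 4,6-O-benzylidene-3-deoxy-3-C-[(3S)-3-hydroxy-6-methylhepta-1,5-dien-2-yl]-2-O-(4-methoxybenzyl)-α-D-mannopyranoside | CO[C@H]1O[C@@H]2CO[C@@H](c3ccccc3)O[C@H]2[C@H](C(=C)[C@@H](O)CC=C(C)C)[C@@H]1OCc1ccc(OC)cc1 | intermediate
14 | methyl 4,6-O-benzylidene-3-deoxy-2-O-(4-methoxybenzyl)-3-C-[(3S)-3-(4-methoxybenzyloxy)-6-methylhepta-1,5-dien-2-yl]-α-D-mannopyranoside | CO[C@H]1O[C@@H]2CO[C@@H](c3ccccc3)O[C@H]2[C@H](C(=C)[C@@H](OCc2ccc(OC)cc2)CC=C(C)C)[C@@H]1OCc1ccc(OC)cc1 | intermediate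
15 | methyl 3-deoxy-2-O-(4-methoxybenzyl)-3-C-[(3S)-3-(4-methoxybenzyloxy)-6-methylhepta-1,5-dien-2-yl]-α-D-mannopyranoside | C=C([C@@H]1[C@H](OCc2ccc(OC)cc2)[C@@H](OC)O[C@H](CO)[C@H]1O)[C@H](CC=C(C)C)OCc1ccc(OC)cc1 | intermediate
16 | methyl 3,6-dideoxy-6-iodo-2-O-(4-methoxybenzyl)-3-C-[(3S)-3-(4-methoxybenzyloxy)-6-methylhepta-1,5-dien-2-yl]-α-D-mannopyranoside | C=C([C@@H]1[C@H](OCc2ccc(OC)cc2)[C@@H](OC)O[C@H](CI)[C@H]1O)[C@H](CC=C(C)C)OCc1ccc(OC)cc1 | intermediate
17 | methyl 4-O-acetyl-3,6-dideoxy-6-iodo-2-O-(4-methoxybenzyl)-3-C-[(3S)-3-(4-methoxybenzyloxy)-6-methylhepta-1,5-dien-2-yl]-α-D-mannopyranoside | C=C([C@@H]1[C@H](OCc2ccc(OC)cc2)[C@@H](OC)O[C@H](CI)[C@H]1OC(C)=O)[C@H](CC=C(C)C)OCc1ccc(OC)cc1 | intermediate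
18 | methyl 4-O-acetyl-3,6-dideoxy-2-O-(4-methoxybenzyl)-3-C-[(3S)-3-(4-methoxybenzyloxy)-6-methylhepta-1,5-dien-2-yl]-α-D-lyxo-hex-5-enopyranoside | C=C([C@@H]1[C@H](OCc2ccc(OC)cc2)[C@@H](OC)OC(=C)[C@H]1OC(C)=O)[C@H](CC=C(C)C)OCc1ccc(OC)cc1 | intermediate
19 | 4-O-acetyl-3,6-dideoxy-2-O-(4-methoxybenzyl)-3-C-[(3S)-3-(4-methoxybenzyloxy)-6-methylhepta-1,5-dien-2-yl]-6-(trifluoroacetoxymercurio)-D-lyxo-hexos-5-ulose (open chain) | C=C([C@H]([C@H](OCc1ccc(OC)cc1)C=O)[C@H](OC(C)=O)C(=O)C[Hg]OC(=O)C(F)(F)F)[C@H](CC=C(C)C)OCc1ccc(OC)cc1 | intermediate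
20 | 6-acetoxy-3-hydroxy-2-(4-methoxybenzyloxy)-1-[(3S)-3-(4-methoxybenzyloxy)-6-methylhepta-1,5-dien-2-yl]cyclohexan-5-one (target numbering) | C=C([C@@H]1[C@H](OCc2ccc(OC)cc2)[C@@H](O)CC(=O)[C@H]1OC(C)=O)[C@H](CC=C(C)C)OCc1ccc(OC)cc1 | intermediate
21 | C3 methanesulfonate of 20 | C=C([C@@H]1[C@H](OCc2ccc(OC)cc2)[C@@H](OS(C)(=O)=O)CC(=O)[C@H]1OC(C)=O)[C@H](CC=C(C)C)OCc1ccc(OC)cc1 | intermediate
22 | 6-acetoxy-2-(4-methoxybenzyloxy)-1-[(3S)-3-(4-methoxybenzyloxy)-6-methylhepta-1,5-dien-2-yl]cyclohex-3-en-5-one | C=C([C@@H]1[C@H](OCc2ccc(OC)cc2)C=CC(=O)[C@H]1OC(C)=O)[C@H](CC=C(C)C)OCc1ccc(OC)cc1 | intermediate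
23 | 4-iodo derivative of 22 | C=C([C@@H]1[C@H](OCc2ccc(OC)cc2)C=C(I)C(=O)[C@H]1OC(C)=O)[C@H](CC=C(C)C)OCc1ccc(OC)cc1 | intermediate
24 | 4-methyl derivative of 22 | C=C([C@@H]1[C@H](OCc2ccc(OC)cc2)C=C(C)C(=O)[C@H]1OC(C)=O)[C@H](CC=C(C)C)OCc1ccc(OC)cc1 | intermediate
25 | 6-acetoxy-2-hydroxy-1-[(3S)-3-hydroxy-6-methylhepta-1,5-dien-2-yl]-4-methylcyclohex-3-en-5-one | C=C([C@@H]1[C@H](O)C=C(C)C(=O)[C@H]1OC(C)=O)[C@H](CC=C(C)C)O | intermediate
26 | 6-acetoxy-3,4-epoxy-2-hydroxy-1-[(3S)-3-hydroxy-6-methylhepta-1,5-dien-2-yl]-4-methylcyclohexan-5-one | C=C([C@@H]1[C@H](O)[C@@H]2O[C@]2(C)C(=O)[C@H]1OC(C)=O)[C@H](CC=C(C)C)O | intermediate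
27 | tiglic acid, (E)-2-methylbut-2-enoic acid | C/C=C(\C)C(=O)O | starting material
28 | 6-acetoxy-3,4-epoxy-4-methyl-2-tigloyloxy-1-[(3S)-6-methyl-3-tigloyloxyhepta-1,5-dien-2-yl]cyclohexan-5-one | C=C([C@@H]1[C@H](OC(=O)/C(C)=C/C)[C@@H]2O[C@]2(C)C(=O)[C@H]1OC(C)=O)[C@H](CC=C(C)C)OC(=O)/C(C)=C/C | intermediate
29 | CNP0407453.3, (1R,2S,3S,4S,6S,8S,10R) in target numbering | C=C([C@@H]1[C@H](OC(=O)/C(C)=C/C)[C@@H]2O[C@]2(C)C(=O)[C@H]1OC(C)=O)[C@H](C[C@H]1OC1(C)C)OC(=O)/C(C)=C/C | target

**Step count**

Total: 23 steps. Longest linear sequence: 22 steps (steps 1–7 and 9–23 from epoxide 1); step 8 is a one-step side branch.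

**Steps most likely to fail**

Step 21 (directed epoxidation). The risk is poor facial selectivity. Peroxide that is not held by the C2 oxygen prefers axial attack at C3 on the face away from O2 and the side chain, and the peroxide anion may also cleave the C6 acetate.
Fallback, from 24 back to 26: Luche reduction of 24 (NaBH4, CeCl3·7H2O, MeOH, −78 °C) should give the 5-hydroxy compound F1 with the new hydroxyl on the face of O2 (axial hydride delivery, hydroxyl trans to the C6 acetate). VO(acac)2 with t-BuOOH in toluene then delivers oxygen to C3=C4 from the face of that allylic hydroxyl, giving the epoxy alcohol F2. Dess–Martin oxidation restores the ketone as the bis-PMB epoxy ketone F3, and DDQ as in step 20 gives 26.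

Step 16 (key carbocyclization). The risks are sequestration of the mercury catalyst by mercuration of the side-chain alkenes, and a slow aldol closure beside the bulky equatorial branch that stalls at the open chain.
Fallback, from 18 back to 20: metal-free hydration of the enol ether with dilute aqueous acid in THF, with loss of methanol, gives the open-chain keto aldehyde 4-O-acetyl-3,6-dideoxy-2-O-(4-methoxybenzyl)-3-C-[(3S)-3-(4-methoxybenzyloxy)-6-methylhepta-1,5-dien-2-yl]-D-lyxo-hexos-5-ulose F4. An amine-catalysed intramolecular aldol addition of its methyl ketone to the aldehyde (L-proline, DMSO, rt) closes the same C3–C4 bond and returns to 20.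

Step 3 (methoxymethylenation). The risks are incomplete olefination of the hindered ketone and base-induced epimerisation at C2 or β-elimination of the ulose.

**Further compounds**

F1 | step 21 | 6-acetoxy-5-hydroxy-2-(4-methoxybenzyloxy)-1-[(3S)-3-(4-methoxybenzyloxy)-6-methylhepta-1,5-dien-2-yl]-4-methylcyclohex-3-ene (5-OH cis to O2) | C=C([C@@H]1[C@H](OCc2ccc(OC)cc2)C=C(C)[C@H](O)[C@H]1OC(C)=O)[C@H](CC=C(C)C)OCc1ccc(OC)cc1
F2 | step 21 | 3,4-epoxide of F1 (oxirane cis to the 5-OH and O2) | C=C([C@@H]1[C@H](OCc2ccc(OC)cc2)[C@@H]2O[C@]2(C)[C@H](O)[C@H]1OC(C)=O)[C@H](CC=C(C)C)OCc1ccc(OC)cc1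
F3 | step 21 | 6-acetoxy-3,4-epoxy-2-(4-methoxybenzyloxy)-1-[(3S)-3-(4-methoxybenzyloxy)-6-methylhepta-1,5-dien-2-yl]-4-methylcyclohexan-5-one | C=C([C@@H]1[C@H](OCc2ccc(OC)cc2)[C@@H]2O[C@]2(C)C(=O)[C@H]1OC(C)=O)[C@H](CC=C(C)C)OCc1ccc(OC)cc1
F4 | step 16 | 4-O-acetyl-3,6-dideoxy-2-O-(4-methoxybenzyl)-3-C-[(3S)-3-(4-methoxybenzyloxy)-6-methylhepta-1,5-dien-2-yl]-D-lyxo-hexos-5-ulose | C=C([C@H]([C@H](OCc1ccc(OC)cc1)C=O)[C@H](OC(C)=O)C(C)=O)[C@H](CC=C(C)C)OCc1ccc(OC)cc1
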